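The readings stem from a simulated flask from invented constants, and the scatter is random.

A small charge poses the question here: c(nucleophile) is 0.264 M against c(electrophile) 0.33 M, so there is less nucleophile than electrophile, while free base is the charge that varies from flask to flask.

| flask | electrophile | nucleophile | free base | remark | time |
|---|---|---|---|---|---|
| ash | 0.33 M | 0.264 M | 0.38 M | run made earlier |  |
| alder | 0.33 M | 0.264 M | 0.55 M | run made earlier |  |
| birch | 0.33 M | 0.264 M | 0.63 M | run made earlier |  |
| teal | 0.33 M | 0.264 M | 0.400 M |  | 2.0 min |
| blue | 0.33 M | 0.264 M | 0.890 M |  | 2.0 min |
| amber | 0.33 M | 0.264 M | 0.590 M |  | 2.0 min |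

| run | time / s | electrophile / % | target / % |
|---|---|---|---|
| ash | 10.0 | 55 | 18 |
| ash | 15.0 | 48 | 9 |
| ash | 30.0 | 37 | 5 |
| ash | 60.0 | 27 | 1 |
| alder | 12.0 | 50 | 12 |
| alder | 25.0 | 39 | 5 |
| alder | 40.0 | 31 | 4 |
| alder | 50.0 | 29 | 2 |
| alder | 60.0 | 23 | 3 |
| birch | 10.0 | 54 | 17 |
| birch | 15.0 | 50 | 10 |
| birch | 30.0 | 35 | 4 |
| birch | 60.0 | 25 | 0 |

(standard deviation of a reading: 2 percentage points)

- a reading or a percentage of target counts all its forms, free or not

- part of the electrophile that has reacted at the end, teal
- part of the electrophile that has reacted at the end, blue
- part of the electrophile that has reacted at the end, amber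
- what raising the concentration of free base from its lowest to its highest value here does to the part of the electrophile that has reacted (changes below 5 percentage points count as none) (no change / it falls / it rises)

I work with the share of electrophile left, not the share reacted. If the two react one to one, the nucleophile is the limiting reagent, and I call the floor the share of the charged electrophile it cannot reach, (c(electrophile) − c(nucleophile))/c(electrophile): 20.0%. A run that gets there has 80.0% reacted.

My objection is time, since at 60.0 s ash, alder and birch still read 27%, 23% and 25%. With e the share left, a one-to-one second-order step makes ln(e/(e − floor)) straight in time, starting from 0.223. Birch gives 1.61 at 60.0 s, so at 2.0 min the line reaches 3.00, e is 21.1%, and 78.9% has reacted. Birch at 30.0 s gives 0.847 against 0.916 on the line, that is, a reading of 35% against 33.3% on the line.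

But the excess over the floor in birch is 5 percentage points, with a scatter of 2 points. Starting from ash's reading instead gives 78.2% reacted, and from alder's 79.6%.

A harder doubt is that target in ash reads 1% at 60.0 s, which by these readings puts 72.0% of the electrophile charged in something unread. If the loss of target took more electrophile, the floor fails, yet alder's reading of 23% at 60.0 s is still more than the floor. The readings at 60.0 s do not follow the order of free base, but blue at 0.890 M lies beyond birch's 0.63 M, so I trust blue less. I commit to 78.9% in teal, blue and amber, with no change.

The forecast gives 78.5% for teal, 78.5% for blue, 78.5% for amber and no change, a little less than my figure: “The ceiling is 80% unless another pathway exists.”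

The flask gives 79.8% for teal, 79.8% for blue and 79.8% for amber, and the trend is no change, a change of 0.018 points.

    electrophile + nucleophile → acid set free + target (k = 1.10 L mol⁻¹ s⁻¹)
    nucleophile + acid set free ⇌ protonated nucleophile, settled at all times (K = 2100 L mol⁻¹)
    acid set free + free base ⇌ salt of the base (K = 240 L mol⁻¹, k = 2.50 L mol⁻¹ s⁻¹)
    crystals ⇌ target, rate k4*(cs4 - [target]) while solid is left; crystals form when [target] > cs4 (solubility = 0.0550 M, k = 22.0 s⁻¹)
    target → over-reaction product (k = 0.180 s⁻¹)
    acid set free → by-product carried off (k = 2.80 s⁻¹)

In amber the nucleophile is down to 0.17% of its charge at 2.00 min, and a nucleophile charge of 0.247 M, with the rest held, moves the answer by 5 points. For a neighbour of blue charged with 0.11 M of nucleophile the floor comes to 66.7%, and that flask ends with 66.7% of its electrophile left.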